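With the arene numbered C1 (CH2SO2CH3), C2 (Br), C3 (OH), C4 (OH), C5 (Br), C6 (Br), five contiguous ring carbons, C1 to C5, the exocyclic CH2 on C1 and the vicinal oxygens on C3 and C4 already exist in kojic acid as C2 to C6 of its 4-pyranone ring; C6 of the target corresponds to the pyranone oxygen. The route therefore disconnects C5–C6 and C6–C1: a single operation replaces that ring oxygen by the carbon of nitromethane, builds the benzene ring and leaves NO2 on C6 as a masked bromine. Its substrate is O5-methylated kojic acid carrying CH2SO2CH3 in place of CH2OH.

Key step: step 4

Remark: the target is achiral, so no stereocentre has to be set. The ring numbering above is used for all arenes, and pyranone positions are cited by their own locants (O1, C2–C6).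

Step 1
Reactants: 1 kojic acid, 5-hydroxy-2-(hydroxymethyl)-4H-pyran-4-one
Product: 2 2-(hydroxymethyl)-5-methoxy-4H-pyran-4-one
Conditions: Me2SO4 (1.1 equiv), KOH (1.1 equiv), H2O, 0 → 20 °C
Reagents that add atoms: dimethyl sulfate, COS(=O)(=O)OC
Why: One equivalent of hydroxide ionises only the enolic 5-OH, which is far more acidic than the primary alcohol, so the Williamson-type O-methylation should occur at O5 alone; capping O5 first means no enolate can form in the later base-mediated ring exchange.

Step 2
Reactants: 2 2-(hydroxymethyl)-5-methoxy-4H-pyran-4-one
Product: 3 2-(chloromethyl)-5-methoxy-4H-pyran-4-one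
Conditions: SOCl2 (1.5 equiv), CH2Cl2, 0 → 20 °C
Reagents that add atoms: thionyl chloride, O=S(Cl)Cl
Why: Deoxychlorination of an activated primary alcohol with thionyl chloride should be clean because the only other hydroxyl is already methylated and the vinylogous-ester ring is inert to the reagent.

Step 3
Reactants: 3 2-(chloromethyl)-5-methoxy-4H-pyran-4-one; 4 sodium methanesulfinate
Product: 5 5-methoxy-2-[(methylsulfonyl)methyl]-4H-pyran-4-one
Conditions: MeSO2Na (1.5 equiv), DMF, 60 °C
Reagents that add atoms: none
Why: SN2 displacement of the soft, allylic-type primary chloride by the ambident sulfinate should proceed through sulfur to give the sulfone, and as no base is present the acidic CH2 of the product cannot be alkylated a second time.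

Step 4
Reactants: 5 5-methoxy-2-[(methylsulfonyl)methyl]-4H-pyran-4-one; 6 nitromethane
Product: 8 2-methoxy-5-[(methylsulfonyl)methyl]-4-nitrophenol, via open-chain nitro diketone 7 (not isolated)
Conditions: CH3NO2 (10 equiv), t-BuOK (3 equiv), t-BuOH, 20 → 80 °C; then 1 M HCl
Reagents that add atoms: none
Why: The nitronate of 6 should add in conjugate fashion to the unsubstituted C6 next to the ring oxygen, the adduct should open by beta-elimination of that oxygen to the enolate of 7, and the re-deprotonated nitromethyl carbon should then attack the unmasked C2 ketone in a nitro-aldol (Henry) closure, after which loss of water and enolisation of the former C4 carbonyl give the phenoxide of 8; attack at C2 instead converges on the same arene, since the incoming carbon ends bonded to both C2 and C6. This is the known base-mediated exchange of the ring oxygen of 4-pyranones (and pyrylium salts) for the carbon of nitromethane, giving 4-nitrophenols, here applied to a kojic acid ether. The one ring formed, the benzene ring, closes 6-exo-trig at the ketone carbonyl, and no stereocentre arises. The step needs the nitronate to attack a ring carbon flanking oxygen, not the carbonyl, and needs the substrate not to be lost as its sulfonyl-stabilised carbanion: the carbonyl is a deactivated vinylogous ester, and a large excess of nitromethane over base keeps deprotonation of CH2SO2CH3 reversible, so neutral 5 is regenerated and removed irreversibly by aromatisation. The substitution pattern of 8 follows from the substrate alone, the old carbonyl carbon becoming C3–OH para to the nitro group on C6, with OCH3 on C4 and the sulfonylmethyl arm on C1.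

Step 5
Reactants: 8 2-methoxy-5-[(methylsulfonyl)methyl]-4-nitrophenol
Product: 9 1,2-dimethoxy-4-[(methylsulfonyl)methyl]-5-nitrobenzene
Conditions: MeI (1.2 equiv), K2CO3 (1.5 equiv), acetone, 50 °C
Reagents that add atoms: iodomethane, CI
Why: Williamson etherification of the acidic para-nitrophenol should be selective because carbonate in acetone barely ionises the benzylic sulfone CH2 and the near-stoichiometric iodomethane is taken up by the phenoxide; the capped phenol keeps the later aniline from oxidising and its diazonium from collapsing to a quinone diazide.

Step 6
Reactants: 9 1,2-dimethoxy-4-[(methylsulfonyl)methyl]-5-nitrobenzene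
Product: 10 4,5-dimethoxy-2-[(methylsulfonyl)methyl]aniline
Conditions: H2 (1 atm), 10% Pd/C, EtOAc/MeOH, 20 °C
Reagents that add atoms: none
Why: Catalytic hydrogenation of an aromatic nitro group over palladium on carbon should leave the sulfone and aryl ethers untouched, and it is placed before any bromine is on the ring so that hydrodehalogenation cannot occur.

Step 7
Reactants: 10 4,5-dimethoxy-2-[(methylsulfonyl)methyl]aniline
Product: 12 1-bromo-4,5-dimethoxy-2-[(methylsulfonyl)methyl]benzene, via arenediazonium bromide 11 (not isolated)
Conditions: NaNO2 (1.1 equiv), 48% aq. HBr, MeCN, 0 °C; then added to CuBr (0.5 equiv), 48% aq. HBr, 60 °C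
Reagents that add atoms: hydrogen bromide, Br; sodium nitrite, O=N[O-].[Na+] (nitrogen of 11 only)
Why: In this Sandmeyer reaction electron transfer from monovalent copper (CuBr) to 11 should release N2 and an aryl radical that takes bromine from the divalent copper bromide (CuBr2) formed in the cycle, placing Br on C6; the strongly acidic medium keeps the neighbouring sulfonyl-activated CH2 un-ionised, and running the cold diazonium solution straight into hot CuBr/HBr should let bromine transfer outrun any attack of that carbon on the diazonium group.

Step 8
Reactants: 12 1-bromo-4,5-dimethoxy-2-[(methylsulfonyl)methyl]benzene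
Product: 13 4-bromo-5-[(methylsulfonyl)methyl]benzene-1,2-diol
Conditions: BBr3 (4 equiv), CH2Cl2, −78 → 20 °C; then H2O
Reagents that add atoms: none
Why: Lewis-acid cleavage of aryl methyl ethers (boron coordination at oxygen, bromide attack at methyl, hydrolysis of the aryl borate on work-up) should free both hydroxyls while the sulfone and aryl bromide are inert, the excess reagent covering any coordination to the sulfonyl oxygens.

Step 9
Reactants: 13 4-bromo-5-[(methylsulfonyl)methyl]benzene-1,2-diol
Product: 14 3,4,6-tribromo-5-[(methylsulfonyl)methyl]benzene-1,2-diol
Conditions: Br2 (2.2 equiv), AcOH, 20 °C, dark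
Reagents that add atoms: bromine, BrBr
Why: Electrophilic aromatic bromination should fill the only two ring positions left, C2 and C5, each ortho to a free hydroxyl, so no regiochemical choice exists; ipso attack at C1 is not expected because a sulfonyl-substituted methyl cation is a hopeless leaving group.

Compound list
1 | kojic acid, 5-hydroxy-2-(hydroxymethyl)-4H-pyran-4-one | OCc1cc(=O)c(O)co1 | starting material
2 | 2-(hydroxymethyl)-5-methoxy-4H-pyran-4-one | COc1coc(CO)cc1=O | intermediate
3 | 2-(chloromethyl)-5-methoxy-4H-pyran-4-one | COc1coc(CCl)cc1=O | intermediate
4 | sodium methanesulfinate | CS(=O)[O-].[Na+] | starting material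
5 | 5-methoxy-2-[(methylsulfonyl)methyl]-4H-pyran-4-one | COc1coc(CS(C)(=O)=O)cc1=O | intermediate
6 | nitromethane | C[N+](=O)[O-] | starting material
7 | (5E)-5-methoxy-1-(methylsulfonyl)-7-nitrohept-5-ene-2,4-dione (open-chain nitro diketone, present as its enolate; drawn with the alkene geometry needed for closure, the isomers interconverting through the allylic nitronate) | CS(=O)(=O)CC(=O)CC(=O)/C(OC)=C\C[N+](=O)[O-] | intermediate (not isolated)
8 | 2-methoxy-5-[(methylsulfonyl)methyl]-4-nitrophenol | CS(=O)(=O)Cc1cc(O)c(OC)cc1[N+](=O)[O-] | intermediate
9 | 1,2-dimethoxy-4-[(methylsulfonyl)methyl]-5-nitrobenzene | COc1cc(CS(C)(=O)=O)c([N+](=O)[O-])cc1OC | intermediate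
10 | 4,5-dimethoxy-2-[(methylsulfonyl)methyl]aniline | COc1cc(CS(C)(=O)=O)c(N)cc1OC | intermediate
11 | 4,5-dimethoxy-2-[(methylsulfonyl)methyl]benzenediazonium bromide | COc1cc(CS(C)(=O)=O)c([N+]#N)cc1OC.[Br-] | intermediate (not isolated)
12 | 1-bromo-4,5-dimethoxy-2-[(methylsulfonyl)methyl]benzene | COc1cc(CS(C)(=O)=O)c(Br)cc1OC | intermediate
13 | 4-bromo-5-[(methylsulfonyl)methyl]benzene-1,2-diol | CS(=O)(=O)Cc1cc(O)c(O)cc1Br | intermediate
14 | 3,4,6-tribromo-5-[(methylsulfonyl)methyl]benzene-1,2-diol | CS(=O)(=O)Cc1c(Br)c(O)c(O)c(Br)c1Br | target

Total step count: 9. Longest linear sequence: 9 steps, from 1 to 14; the route is fully linear, with 4 and 6 entering as one-step building blocks.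

Steps most likely to fail

Step 4. The base may hold the pyranone as its sulfonyl-stabilised carbanion, an electron-rich species that no longer accepts the nitronate. That carbanion may also add to a second pyranone, or nitromethane may self-condense before the ring exchange takes place. The fallback removes the acidity and sets out from 3. Displacement of the chloride with NaSMe (THF/MeOH, 0 °C) should give 5-methoxy-2-[(methylsulfanyl)methyl]-4H-pyran-4-one F1, whose CH2 is no more acidic than the methyl groups of the simple 2,6-dialkyl-4-pyranones on which this ring exchange is established. The same treatment with 6 and t-BuOK in t-BuOH should then give 2-methoxy-5-[(methylsulfanyl)methyl]-4-nitrophenol F2. Oxidation at sulfur with H2O2 and catalytic Na2WO4 in MeOH returns to the route at 8.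

Step 7. The diazonium group may be captured by the neighbouring acidic benzylic carbon, closing to an indazole, or hydrolysed to a phenol before bromine is transferred. The fallback avoids the diazonium altogether and sets out from 9. Palladium-catalysed reductive denitration (Pd(acac)2, BrettPhos, K3PO4, 2-propanol, 130 °C) should give 1,2-dimethoxy-4-[(methylsulfonyl)methyl]benzene F3, and BBr3 in CH2Cl2 should then give 4-[(methylsulfonyl)methyl]benzene-1,2-diol F4. Bromine (3.3 equiv) in AcOH should fill all three free positions C2, C5 and C6, each ortho or para to a hydroxyl, so that the C6 bromine comes from electrophilic substitution instead; the route is rejoined at the target 14.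

Step 9. Bromine may oxidise the catechol to its ortho-quinone, or substitution may stall after the first bromine, the C2 position being flanked by two substituents. The fallback reverses the order of the last two operations and sets out from 12. Exhaustive bromination of the non-oxidisable dimethyl ether with Br2 and Fe powder (FeBr3 formed in the flask) in CHCl3 at reflux should give 1,2,4-tribromo-5,6-dimethoxy-3-[(methylsulfonyl)methyl]benzene F5. BBr3 in CH2Cl2 then frees the catechol as the final operation and arrives at 14, so that no free catechol ever meets bromine.

Further compounds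
F1 | step 4 | 5-methoxy-2-[(methylsulfanyl)methyl]-4H-pyran-4-one | COc1coc(CSC)cc1=O
F2 | step 4 | 2-methoxy-5-[(methylsulfanyl)methyl]-4-nitrophenol | CSCc1cc(O)c(OC)cc1[N+](=O)[O-]
F3 | step 7 | 1,2-dimethoxy-4-[(methylsulfonyl)methyl]benzene | COc1ccc(CS(C)(=O)=O)cc1OC
F4 | step 7 | 4-[(methylsulfonyl)methyl]benzene-1,2-diol | CS(=O)(=O)Cc1ccc(O)c(O)c1
F5 | step 9 | 1,2,4-tribromo-5,6-dimethoxy-3-[(methylsulfonyl)methyl]benzene | COc1c(Br)c(CS(C)(=O)=O)c(Br)c(Br)c1OC
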